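The route rests on cutting the biaryl bond between the ether-bearing allylbenzene ring (ring A) and the 3-allyl-4-hydroxyphenyl ring (ring B). The key step exploits the ortho relationship in ring A between the biaryl carbon and the carbon carrying the tertiary C4–O ether. A nitro group at the biaryl carbon first activates the neighbouring C–F for SNAr by the hindered eudesmane C4 alkoxide, and is then itself the leaving group in a Pd/BrettPhos denitrative Suzuki–Miyaura coupling with an unprotected ring-B boronate. The precursor is thus a 2-nitroaryl ether, not an aryl halide. The decalin comes from (+)-dihydrocarvone; C10 is auxiliary-controlled, and C5 and C4 are set in one reductive enolate hydroxylation.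

Key step: step 9

Remark: names use eudesmane numbering (C4 ring carbinol, C5/C10 ring fusion, C7 side-chain carbon, C11 side-chain carbinol) with α/β descriptors (10-CH3 = β). Commercial (+)-dihydrocarvone contains its C2 epimer, which converges in step 1.

Step 1
Reactants: 1 (+)-dihydrocarvone
Product: 4 (+)-α-cyperone, via imine 2 (not isolated), via diketone 3 (not isolated)
Conditions: (R)-(+)-1-phenylethylamine, TsOH (cat.), toluene, reflux (Dean–Stark); ethyl vinyl ketone, THF, 40 °C; 10% aq AcOH, rt; then NaOMe, MeOH, 60 °C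
Reagents that add atoms: ethyl vinyl ketone, C=CC(=O)CC
Why: Robinson annulation in its chiral-imine variant, in which the secondary enamine tautomer of 2 adds to the enone at the more substituted α-carbon on the face dictated by the (R)-1-phenylethyl group (setting quaternary C10 as 10β-CH3 relative to the purchased C7 center) and methoxide-mediated aldol condensation of 3 closes ring A.

Step 2
Reactants: 4 (+)-α-cyperone
Product: 6 4α-hydroxy-5α-eudesm-11-en-3-one, via lithium enolate 5 (not isolated)
Conditions: Li (2.2 equiv), t-BuOH (1.0 equiv), NH3(l)/THF, −78 °C; NH3 evaporated; 2-(phenylsulfonyl)-3-phenyloxaziridine (1.5 equiv), THF, −78 → 0 °C; aq NH4Cl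
Reagents that add atoms: 2-(phenylsulfonyl)-3-phenyloxaziridine, O=S(=O)(c1ccccc1)N1OC1c1ccccc1
Why: Dissolving-metal (Birch-type) enone reduction should give the Δ3 lithium enolate regiospecifically with C5 protonated from the α face (trans-decalin), and N-sulfonyloxaziridine enolate hydroxylation should then occur at C4 anti to the syn-axial C10 methyl, giving 4α-OH/4β-CH3.

Step 3
Reactants: 6 4α-hydroxy-5α-eudesm-11-en-3-one
Product: 8 5α-eudesm-11-en-4α-ol (selin-11-en-4α-ol), via tosylhydrazone 7 (not isolated)
Conditions: TsNHNH2, EtOH, 70 °C; then catecholborane (3 equiv), CHCl3, 0 °C → rt; NaOAc·3H2O, reflux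
Reagents that add atoms: none
Why: Caglioti-type tosylhydrazone reduction with catecholborane removes the C3 carbonyl through an alkyldiazene under near-neutral conditions, which should leave the tertiary alcohol, the C4/C5 stereocenters and the isopropenyl group untouched.

Step 4
Reactants: 8 5α-eudesm-11-en-4α-ol; 9 4-bromo-1-fluoro-2-nitrobenzene
Product: 11 4α-(4-bromo-2-nitrophenoxy)-5α-eudesm-11-ene, via potassium alkoxide 10 (not isolated)
Conditions: KHMDS (1.05 equiv), THF, 0 °C; then 9, 18-crown-6 (cat.), 0 °C → rt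
Reagents that add atoms: none
Why: SNAr, in which the ortho-nitro group activates the C–F bond enough for displacement by the hindered tertiary alkoxide at low temperature; the C4–O bond is not broken, so C4 keeps its configuration.

Step 5
Reactants: 11 4α-(4-bromo-2-nitrophenoxy)-5α-eudesm-11-ene
Product: 13 4α-(4-bromo-2-nitrophenoxy)-5α-eudesman-11-ol, via organomercurial 12 (not isolated)
Conditions: Hg(OAc)2 (1.1 equiv), THF/H2O, rt; then NaBH4, 3 M NaOH, 0 °C
Reagents that add atoms: water, O
Why: Markovnikov oxymercuration–demercuration hydrates the only alkene present (the allyl groups are introduced later for this reason) to the tertiary C11 alcohol, while the nitroarene, the aryl bromide and the electron-poor aryl ether are inert.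

Step 6
Reactants: 13 4α-(4-bromo-2-nitrophenoxy)-5α-eudesman-11-ol
Product: 14 4α-(4-allyl-2-nitrophenoxy)-5α-eudesman-11-ol
Conditions: allylSnBu3, Pd(PPh3)4 (5 mol%), toluene, 90 °C
Reagents that add atoms: allyltributylstannane, C=CC[Sn](CCCC)(CCCC)CCCC
Why: Stille allylation, in which Pd(0)/PPh3 inserts into C–Br only (C–NO2 is inert with this ligand) and allyl transfer from tin gives the terminal allyl arene.

Step 7
Reactants: 15 4-(4,4,5,5-tetramethyl-1,3,2-dioxaborolan-2-yl)phenol
Product: 16 2-[4-(allyloxy)phenyl]-4,4,5,5-tetramethyl-1,3,2-dioxaborolane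
Conditions: allyl bromide, K2CO3, acetone, 55 °C
Reagents that add atoms: allyl bromide, C=CCBr
Why: Williamson etherification of the phenoxide under anhydrous carbonate conditions that the pinacol boronate tolerates.

Step 8
Reactants: 16 2-[4-(allyloxy)phenyl]-4,4,5,5-tetramethyl-1,3,2-dioxaborolane
Product: 17 2-allyl-4-(4,4,5,5-tetramethyl-1,3,2-dioxaborolan-2-yl)phenol
Conditions: N,N-diethylaniline, 195 °C
Reagents that add atoms: none
Why: Aromatic Claisen [3,3] rearrangement delivers the allyl group to one of the two equivalent free ortho positions (para is blocked by boron) and tautomerization restores the phenol.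

Step 9
Reactants: 14 4α-(4-allyl-2-nitrophenoxy)-5α-eudesman-11-ol; 17 2-allyl-4-(4,4,5,5-tetramethyl-1,3,2-dioxaborolan-2-yl)phenol
Product: 18 target biaryl ether (CNP0219722.1)
Conditions: Pd(acac)2 (5 mol%), BrettPhos (20 mol%), 18-crown-6 (10 mol%), K3PO4·nH2O (3 equiv), 17 (2 equiv), 1,4-dioxane, 130 °C
Reagents that add atoms: none
Why: Pd(0)/BrettPhos binds the nitroarene η2 and inserts into the Ar–NO2 bond of 14, the aryl–Pd nitrite undergoes transmetalation with the phosphate/hydroxide-activated boronate 17, and reductive elimination forms the biaryl bond. The closest known reaction type is the denitrative Suzuki–Miyaura coupling of nitroarenes, which includes electron-rich alkoxy-substituted substrates. No ring is closed and no stereocenter is created; the four decalin stereocenters should be untouched because the medium is basic and non-ionizing for the tertiary ether and tertiary alcohol. The selectivities needed are C–C over C–O coupling at the free phenol, retention of both terminal allyl groups, and coupling before protodeboronation. These should be secured by fast boron-to-palladium transfer from the boronate para to the phenoxide, by the absence of a hydride source that could move the allyl double bonds, by the nitro group being the only electrophilic site left after step 6, and by the excess of 17.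

Compound list
1 | (+)-dihydrocarvone, (2R,5R)-2-methyl-5-(prop-1-en-2-yl)cyclohexan-1-one | O=C1C[C@H](C(C)=C)CC[C@H]1C | starting material
2 | N-[(R)-1-phenylethyl] imine of dihydrocarvone (C2 labile) | C[C@@H](N=C1C[C@H](C(C)=C)CCC1C)c1ccccc1 | intermediate
3 | (2S,5R)-2-methyl-2-(3-oxopentyl)-5-(prop-1-en-2-yl)cyclohexan-1-one | CCC(=O)CC[C@]1(C)CC[C@@H](C(C)=C)CC1=O | intermediate
4 | (+)-α-cyperone, eudesma-4,11-dien-3-one (10β-CH3, 7β-isopropenyl) | O=C1CC[C@]2(C)CC[C@@H](C(C)=C)CC2=C1C | intermediate
5 | lithium Δ3-enolate of 5α-eudesm-11-en-3-one (trans-fused) | CC1=C(O[Li])CC[C@]2(C)CC[C@@H](C(C)=C)C[C@H]21 | intermediate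
6 | 4α-hydroxy-5α-eudesm-11-en-3-one (4β-CH3, trans-decalin) | O[C@]1(C)C(=O)CC[C@]2(C)CC[C@@H](C(C)=C)C[C@H]21 | intermediate
7 | p-toluenesulfonylhydrazone of 6 | O[C@]1(C)C(=NNS(=O)(=O)c3ccc(C)cc3)CC[C@]2(C)CC[C@@H](C(C)=C)C[C@H]21 | intermediate
8 | 5α-eudesm-11-en-4α-ol (selin-11-en-4α-ol; 4β-CH3, 7β-isopropenyl) | O[C@]1(C)CCC[C@]2(C)CC[C@@H](C(C)=C)C[C@H]21 | intermediate
9 | 4-bromo-1-fluoro-2-nitrobenzene | O=[N+]([O-])c1cc(Br)ccc1F | starting material
10 | potassium 4α-alkoxide of 8 | [K+].[O-][C@]1(C)CCC[C@]2(C)CC[C@@H](C(C)=C)C[C@H]21 | intermediate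
11 | 4α-(4-bromo-2-nitrophenoxy)-5α-eudesm-11-ene | O=[N+]([O-])c1cc(Br)ccc1O[C@]1(C)CCC[C@]2(C)CC[C@@H](C(C)=C)C[C@H]21 | intermediate
12 | 12-(acetoxymercurio)-4α-(4-bromo-2-nitrophenoxy)-5α-eudesman-11-ol (C11 epimers) | O=[N+]([O-])c1cc(Br)ccc1O[C@]1(C)CCC[C@]2(C)CC[C@@H](C(C)(O)C[Hg]OC(C)=O)C[C@H]21 | intermediate
13 | 4α-(4-bromo-2-nitrophenoxy)-5α-eudesman-11-ol | O=[N+]([O-])c1cc(Br)ccc1O[C@]1(C)CCC[C@]2(C)CC[C@@H](C(C)(C)O)C[C@H]21 | intermediate
14 | 4α-(4-allyl-2-nitrophenoxy)-5α-eudesman-11-ol | C=CCc1ccc(O[C@]2(C)CCC[C@]3(C)CC[C@@H](C(C)(C)O)C[C@H]32)c([N+](=O)[O-])c1 | intermediate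
15 | 4-(4,4,5,5-tetramethyl-1,3,2-dioxaborolan-2-yl)phenol | CC1(C)OB(OC1(C)C)c1ccc(O)cc1 | starting material
16 | 2-[4-(allyloxy)phenyl]-4,4,5,5-tetramethyl-1,3,2-dioxaborolane | C=CCOc1ccc(cc1)B1OC(C)(C)C(C)(C)O1 | intermediate
17 | 2-allyl-4-(4,4,5,5-tetramethyl-1,3,2-dioxaborolan-2-yl)phenol | C=CCc1cc(ccc1O)B1OC(C)(C)C(C)(C)O1 | intermediate
18 | target: 4α-[(3',5-diallyl-4'-hydroxybiphenyl-2-yl)oxy]-5α-eudesman-11-ol | C=CCc1ccc(O[C@]2(C)CCC[C@]3(C)CC[C@@H](C(C)(C)O)C[C@H]32)c(-c2ccc(O)c(CC=C)c2)c1 | target

Total step count: 9. Longest linear sequence: 7 (steps 1–6 and 9).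

Steps most likely to fail

Step 9. Oxidative addition into the hindered, electron-rich C–NO2 bond may be slow, and C–O arylation at the free phenol, protodeboronation or palladium-mediated migration of the allyl double bonds at 130 °C may compete. The fallback sets out from 14 and replaces the nitro group by a conventional halide handle. Reduction with Fe/NH4Cl (EtOH/H2O, 70 °C) should give 4α-(4-allyl-2-aminophenoxy)-5α-eudesman-11-ol F1. Aprotic Sandmeyer iodination (t-BuONO, CH2I2, MeCN, 60 °C) should then give 4α-(4-allyl-2-iodophenoxy)-5α-eudesman-11-ol F2. A standard Suzuki–Miyaura coupling of F2 with 17 (Pd(OAc)2/SPhos, K3PO4, THF/H2O, 40 °C) comes back to the route at 18.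

Step 2. Facial selectivity at C4 may be poor, or the enolate may be consumed by proton transfer or by addition to the sulfonimine by-product. The fallback sets out from 4 and also bypasses step 3. Li/NH3 reduction with trapping of the enolate by PhNTf2 should give 5α-eudesma-3,11-dien-3-yl triflate F3. Pd(OAc)2/PPh3-catalysed formate reduction (HCO2H, Bu3N, DMF, 60 °C) should give α-selinene F4. mCPBA (1 equiv, NaHCO3, CH2Cl2, −20 °C) should epoxidize the more electron-rich trisubstituted alkene from the α face to 3α,4α-epoxy-5α-eudesm-11-ene F5. LiEt3BH (THF, reflux) should open F5 at the secondary carbon, returning to the route at 8.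

Step 3. Hydrazone formation at the ketone flanked by the quaternary carbinol may be incomplete, or the C4 oxygen may be lost by elimination during diazene decomposition. The fallback sets out from 6. NaBH4 (MeOH, 0 °C) should give 5α-eudesm-11-ene-3β,4α-diol F6. Selective acylation of the secondary hydroxyl with phenyl chlorothionoformate (pyridine, DMAP, CH2Cl2, 0 °C) should give the 3-O-phenyl thionocarbonate F7. Barton–McCombie deoxygenation (Bu3SnH, AIBN, toluene, 90 °C) returns to the route at 8.

Further compounds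
F1 | step 9 | 4α-(4-allyl-2-aminophenoxy)-5α-eudesman-11-ol | C=CCc1ccc(O[C@]2(C)CCC[C@]3(C)CC[C@@H](C(C)(C)O)C[C@H]32)c(N)c1
F2 | step 9 | 4α-(4-allyl-2-iodophenoxy)-5α-eudesman-11-ol | C=CCc1ccc(O[C@]2(C)CCC[C@]3(C)CC[C@@H](C(C)(C)O)C[C@H]32)c(I)c1
F3 | step 2 | 5α-eudesma-3,11-dien-3-yl trifluoromethanesulfonate | CC1=C(OS(=O)(=O)C(F)(F)F)CC[C@]2(C)CC[C@@H](C(C)=C)C[C@H]21
F4 | step 2 | α-selinene (5α-eudesma-3,11-diene) | CC1=CCC[C@]2(C)CC[C@@H](C(C)=C)C[C@H]21
F5 | step 2 | 3α,4α-epoxy-5α-eudesm-11-ene | O1[C@]2(C)[C@H]1CC[C@]3(C)CC[C@@H](C(C)=C)C[C@H]32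
F6 | step 3 | 5α-eudesm-11-ene-3β,4α-diol | O[C@]1(C)[C@@H](O)CC[C@]2(C)CC[C@@H](C(C)=C)C[C@H]21
F7 | step 3 | 3-O-(phenoxythiocarbonyl) derivative of 5α-eudesm-11-ene-3β,4α-diol | O[C@]1(C)[C@@H](OC(=S)Oc3ccccc3)CC[C@]2(C)CC[C@@H](C(C)=C)C[C@H]21
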